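The numbers are those of an exercise; the run is a simulation.

The vessel changes from set-up to set-up while the charge stays, so the question is what a vessel does to the split between target and side product.

    substrate → intermediate A (k1 = 0.0082 h⁻¹)
    intermediate C → target (k2 = 0.019 h⁻¹)
    intermediate A ⇌ intermediate B (K3 = 0.89, k3 = 9.4 × 10⁻⁴ h⁻¹)
    intermediate A ⇌ intermediate C (K4 = 8.9, k4 = 0.0090 h⁻¹)
    2 substrate → homo dimer (k5 = 0.0059 M⁻¹ h⁻¹)
    intermediate A → side product (k6 = 0.016 h⁻¹)
    intermediate C ⇌ intermediate D (K7 = 0.25, k7 = 0.0081 h⁻¹)

in all of them: substrate 1.5 M

| flask | time | remark |
|---|---|---|
| Saturday's | 2.5 d | plug flow through a tube for 2.5 d, no back-mixing |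
| Thursday's |  | one stirred flow tank at steady state, fed with the mixture as stated, mean residence time 25.0 d |
| Wednesday's |  | one stirred flow tank at steady state, fed with the mixture as stated, mean residence time 2.5 d |
| Sunday's | 2.5 d | a closed flask charged with all of it at once and left for 2.5 d |

- the set-up with the highest share of target in all that became target or side product, at the outlet or at the end ("none" if the first two lie within 2 percentage points) (Saturday's / Thursday's / Wednesday's / Sunday's / none)
- share of target in all that became target or side product, at the outlet or at the end, Saturday's
- share of target in all that became target or side product, at the outlet or at the end, Thursday's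
- share of target in all that became target or side product, at the outlet or at the end, Wednesday's
- share of target in all that became target or side product, at the outlet or at the end, Sunday's

- in percentages every species weighs as the substrate in it: one homo dimer counts as two
- a step written with two of one species runs at k times the square of its concentration and takes two of it each time
- the stated concentrations are those of everything mixed, before any reaction; amounts are the same in each set-up
- run time (Saturday's): 2.5 d

Let a, c, d, p and s be the fractions of the charge standing as intermediate A, intermediate C, intermediate D, target and side product.

*What do you divide by what?* The rate of target by the rate of side product, which is 0.019 h⁻¹ times c over 0.016 h⁻¹ times a, and time has dropped out.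

*But c is unknown.* Take c+d together, since the exchange between intermediate C and intermediate D leaves that sum alone. It fills at 0.0090 h⁻¹ times a and drains through c, to target and back to intermediate A, at 0.0200 h⁻¹ in all. Integrated over a closed flask or a plug of tube, this gives p = gain × s − hold × (c+d). The gain, a selectivity factor, is target won per side product once c+d has emptied: 0.534. The hold is 0.949.

*So what is the ceiling?* In a closed flask or a tube the share tends to 34.8% as c+d goes to zero, and stands beneath that while c+d remains.

*And a tank?* At steady state p over s is exactly the rate ratio, but washout joins the drains of intermediate C, directly and through intermediate D. That adds 0.00206 h⁻¹ on Thursday's and 0.0194 h⁻¹ on Wednesday's. I get 32.6% for Thursday's, which is under the ceiling, and 21.3% for Wednesday's. Substrate does not enter this formula, and on Thursday's the dimer step makes no difference.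

*The tube and the flask?* Here my reckoning stops. The time of the drain of intermediate C, to target and back to intermediate A, is 2.08 d against a run of 2.5 d, and without s and c+d at the end I give no number.

The forecast names Thursday's: 32.6% there, 21.3% on Wednesday's, and 14.6% and 14.6% for Saturday's and Sunday's, where “C is still catching up”. Its tank figures are the same as mine, and its tube and flask figures are ones I did not reach.

The simulation gives Thursday's at 32.6%, Wednesday's 21.3%, and Saturday's and Sunday's 15.3% each. At 2.50 d Saturday's tube holds target 1.76% beside side product 9.75%, with 3.18% as intermediate C and 0.446% as intermediate D. The gain times that side product is 5.21%, and taking off the hold times those intermediates leaves 1.77%. The reading to watch is c+d: the hold times that sum is the gap between target and the gain times side product.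

Left until 10 d, Saturday's tube has side product 29.0%, intermediate C 2.07% and intermediate D 0.634%, so the same line gives target 12.9% and a share of 30.8%. Computed, they are 12.9% and 30.8%.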